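## Retrosynthetic overview

- Numbering: oxolane O1, C2 (ring B, 4-hydroxy-3-methoxyphenyl), spiro C3 (epoxide C6, O7), C4 (carries C8, the benzylic CH2 of ring A, 3-hydroxy-4-methoxyphenyl), C5. The strategy rests on C2, C3 and C4 being contiguous stereocentres with the C3–C6 and C4–C8 bonds cis. C6 and C8 can therefore be tied through a temporary oxygen into a five-membered ring whose C3=C4 enol ether takes up a ketene C5=C2.
- Endgame disconnections: epoxide O7–C6 (from C3–OSiEt3 and C6–OTs), C5 methylene (from lactone C5=O), O1 (Baeyer–Villiger insertion between C5 and C2), C8–H (hydrogenolysis of the temporary C8–O bond).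
- Key disconnection: cyclobutanone C5–C2–C3–C4 by [2+2] cycloaddition of the ring B ketene to an (S)-5-aryl-3-silyloxy-2,5-dihydrofuran (bonds C2–C3 and C4–C5).
- Fragments: the dihydrofuran comes from isovanillin by asymmetric propargylboration, gold-catalysed oxidative cyclisation and kinetic enol silylation; the ketene comes from homovanillic acid.
- Ring order: temporary oxolane (C6–O–C8), cyclobutanone, opening of the temporary ring, γ-lactone then oxolane (O1), epoxide.

Key step: step 7

Assumption: in step 2 the (S)-configured phosphoric acid is taken to direct Si-face attack on the aldehyde, the mirror image of the Re-face sense of the (R)-acid in allyl- and propargylborations of aryl aldehydes; should the sense prove opposite, the (R)-acid is used.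

## Route

Step 1
Reactants: 1 isovanillin
Product: 2 3-(tert-butyldimethylsilyloxy)-4-methoxybenzaldehyde
Conditions: TBSCl, imidazole, DMF, rt
Reagents that add atoms: tert-butyldimethylsilyl chloride, CC(C)(C)[Si](C)(C)Cl
Why: Standard imidazole-promoted silylation of a phenol; the aldehyde is inert.

Step 2
Reactants: 2 3-(tert-butyldimethylsilyloxy)-4-methoxybenzaldehyde; 3 allenylboronic acid pinacol ester
Product: 5 (1S)-1-[3-(tert-butyldimethylsilyloxy)-4-methoxyphenyl]but-3-yn-1-ol, via pinacol borate ester 4 (not isolated)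
Conditions: (S)-3,3'-bis(2,4,6-triisopropylphenyl)-1,1'-binaphthyl-2,2'-diyl hydrogen phosphate ((S)-TRIP, 5 mol %), 4 Å MS, PhMe, 0 °C to rt; aq. NaHCO3 work-up
Reagents that add atoms: none
Why: Chiral phosphoric acid-catalysed asymmetric propargylboration through a closed six-membered transition state (allenyl to propargyl transposition); the acid-bound boronate should be delivered to the Si face of the aldehyde and set C8 as (S).

Step 3
Reactants: 5 (1S)-1-[3-(tert-butyldimethylsilyloxy)-4-methoxyphenyl]but-3-yn-1-ol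
Product: 6 (5S)-5-[3-(tert-butyldimethylsilyloxy)-4-methoxyphenyl]oxolan-3-one
Conditions: Ph3PAuNTf2 (5 mol %), 8-methylquinoline N-oxide (1.5 equiv), ClCH2CH2Cl, rt, no acid additive
Reagents that add atoms: 8-methylquinoline N-oxide, Cc1cccc2ccc[n+]([O-])c12
Why: Gold-catalysed alkyne oxidation with O–H insertion: the N-oxide attacks the internal carbon of the gold-bound alkyne, N–O cleavage gives an α-oxo gold carbene at the terminal carbon (C6), and the C8 hydroxyl traps it to close the oxolan-3-one; C8 is not touched and keeps its configuration.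

Step 4
Reactants: 6 (5S)-5-[3-(tert-butyldimethylsilyloxy)-4-methoxyphenyl]oxolan-3-one
Product: 8 triethyl{[(5S)-5-[3-(tert-butyldimethylsilyloxy)-4-methoxyphenyl]-2,5-dihydrofuran-3-yl]oxy}silane, via lithium enolate 7 (not isolated)
Conditions: LiN(i-Pr)2, THF, −78 °C; Et3SiCl, −78 to −20 °C; cold aq. NaHCO3/pentane work-up
Reagents that add atoms: chlorotriethylsilane, CC[Si](CC)(CC)Cl
Why: Kinetic enolate formation and O-silylation; deprotonation should occur at C4 and not at the O-flanked C6 (lone-pair repulsion disfavours the α-oxy carbanion), and at −78 °C the cyclic enolate should not expel the C8 alkoxide, so C8 stays (S).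

Step 5
Reactants: 9 homovanillic acid
Product: 11 2-[4-(tert-butyldimethylsilyloxy)-3-methoxyphenyl]acetic acid, via bis-silyl ester 10 (not isolated)
Conditions: TBSCl (2.2 equiv), imidazole, DMF, rt; then THF/H2O/AcOH, rt
Reagents that add atoms: tert-butyldimethylsilyl chloride, CC(C)(C)[Si](C)(C)Cl
Why: Exhaustive silylation followed by selective hydrolysis of the far more labile silyl ester; the aryl silyl ether survives dilute acetic acid.

Step 6
Reactants: 11 2-[4-(tert-butyldimethylsilyloxy)-3-methoxyphenyl]acetic acid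
Product: 12 2-[4-(tert-butyldimethylsilyloxy)-3-methoxyphenyl]acetyl chloride
Conditions: (COCl)2, cat. DMF, CH2Cl2, 0 °C to rt; volatiles removed, used crude
Reagents that add atoms: oxalyl chloride, O=C(Cl)C(Cl)=O
Why: Acid chloride formation through the Vilsmeier-type chloroiminium species; all by-products are volatile.

Step 7
Reactants: 8 triethyl{[(5S)-5-[3-(tert-butyldimethylsilyloxy)-4-methoxyphenyl]-2,5-dihydrofuran-3-yl]oxy}silane; 12 2-[4-(tert-butyldimethylsilyloxy)-3-methoxyphenyl]acetyl chloride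
Product: 14 (1S,4S,5R,7S)-4-[3-(tert-butyldimethylsilyloxy)-4-methoxyphenyl]-7-[4-(tert-butyldimethylsilyloxy)-3-methoxyphenyl]-1-(triethylsilyloxy)-3-oxabicyclo[3.2.0]heptan-6-one, via aryl ketene 13 (not isolated)
Conditions: i-Pr2NEt (3 equiv), PhMe, 40 °C, 12 (2.5 equiv) added over 6 h by syringe pump; filtration of the ammonium salt, rapid chromatography on neutral silica
Reagents that add atoms: none
Why: Dehydrochlorination of 12 gives ketene 13, which adds to the electron-rich C3=C4 enol ether in a concerted but asynchronous [2+2] cycloaddition, the ketene carbonyl carbon C5 bonding first to the nucleophilic C4 and the aryl-bearing C2 then closing onto the oxocarbenium-like C3. The closest known reaction type is the ketene–enol ether cycloaddition that gives 3-alkoxy- and 3-silyloxycyclobutanones with this head-to-tail regiochemistry. The cyclobutanone C5–C2–C3–C4 is closed by this intermolecular two-bond cycloaddition and is necessarily cis-fused to the dihydrofuran, which places C6 on C3 cis to C8 on C4. C3 and C4 are controlled by the C8 stereocentre, the ketene approaching the face of the nearly planar ring opposite ring A; C2 is controlled by the ketene geometry, its hydrogen pointing towards the alkene in the transition state so that ring B ends endo, cis to C6 and trans to the Et3SiO group. The step needs regioselectivity (secured by the enol ether polarisation), face selectivity (secured by the allylic aryl group on C8) and kinetic endo selectivity without epimerisation of the acidic C2–H, for which a hindered amine, slow addition of 12 and a non-basic work-up are used.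

Step 8
Reactants: 14 the bicyclic ketone
Product: 15 (2S,3R,4R)-2-[4-(tert-butyldimethylsilyloxy)-3-methoxyphenyl]-4-[3-(tert-butyldimethylsilyloxy)-4-methoxybenzyl]-3-(hydroxymethyl)-3-(triethylsilyloxy)cyclobutan-1-one
Conditions: H2 (1 atm), 10% Pd/C, EtOAc, rt
Reagents that add atoms: none
Why: Catalytic hydrogenolysis; C8–O is the only benzylic carbon–oxygen bond in 14 and carries an electron-rich aryl group, so it should be cleaved to the C8 methylene and the C6 primary alcohol, while the aprotic solvent spares the Et3Si ether and C2, C3 and C4 are untouched.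

Step 9
Reactants: 15 the hydroxymethyl cyclobutanone
Product: 16 [(1R,2S,4R)-2-[4-(tert-butyldimethylsilyloxy)-3-methoxyphenyl]-4-[3-(tert-butyldimethylsilyloxy)-4-methoxybenzyl]-3-oxo-1-(triethylsilyloxy)cyclobutyl]methyl 4-methylbenzenesulfonate
Conditions: TsCl, pyridine, cat. DMAP, CH2Cl2, 0 °C
Reagents that add atoms: 4-toluenesulfonyl chloride, Cc1ccc(S(Cl)(=O)=O)cc1
Why: Sulfonylation of the only free hydroxyl; pyridine is too weak a base to enolise the ketone towards C2, so the endo aryl configuration should hold.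

Step 10
Reactants: 16 the cyclobutanone tosylate
Product: 17 [(2S,3S,4R)-2-[4-(tert-butyldimethylsilyloxy)-3-methoxyphenyl]-4-[3-(tert-butyldimethylsilyloxy)-4-methoxybenzyl]-5-oxo-3-(triethylsilyloxy)oxolan-3-yl]methyl 4-methylbenzenesulfonate
Conditions: mCPBA, NaHCO3, CH2Cl2, 0 °C
Reagents that add atoms: 3-chloroperoxybenzoic acid, O=C(OO)c1cccc(Cl)c1
Why: Baeyer–Villiger oxidation driven by ring strain; in the Criegee intermediate the benzylic C2 migrates in preference to the alkyl C4 and does so with retention, which inserts O1 between C5 and C2 and keeps C2 as set in step 7.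

Step 11
Reactants: 17 the γ-lactone
Product: 18 [(2S,3S,4R)-2-[4-(tert-butyldimethylsilyloxy)-3-methoxyphenyl]-4-[3-(tert-butyldimethylsilyloxy)-4-methoxybenzyl]-5-hydroxy-3-(triethylsilyloxy)oxolan-3-yl]methyl 4-methylbenzenesulfonate (C5 epimers)
Conditions: i-Bu2AlH (1.2 equiv), CH2Cl2, −78 °C; aq. KNaC4H4O6 work-up
Reagents that add atoms: none
Why: Partial reduction of a lactone to the lactol through the aluminium hemiacetal, which is stable at −78 °C; the neopentyl-type tosylate and the silyl ethers are not attacked.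

Step 12
Reactants: 18 the lactol
Product: 19 [(2S,3S,4S)-2-[4-(tert-butyldimethylsilyloxy)-3-methoxyphenyl]-4-[3-(tert-butyldimethylsilyloxy)-4-methoxybenzyl]-3-(triethylsilyloxy)oxolan-3-yl]methyl 4-methylbenzenesulfonate
Conditions: Et3SiH (3 equiv), BF3·OEt2 (1.5 equiv), CH2Cl2, −78 °C; quench cold with Et3N then aq. NaHCO3
Reagents that add atoms: none
Why: Ionic hydrogenation of the lactol: BF3 ionises C5–OH to the cyclic oxocarbenium ion and Et3SiH delivers hydride to C5, which becomes a non-stereogenic methylene; at −78 °C the benzylic C2–O1 bond should not ionise.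

Step 13
Reactants: 19 the oxolane tosylate
Product: 21 (3S,4S,7S)-7-(3-hydroxy-4-methoxybenzyl)-4-(4-hydroxy-3-methoxyphenyl)-1,5-dioxaspiro[2.4]heptane (target), via desilylated hydroxy tosylate 20 (not isolated)
Conditions: Bu4NF (3.5 equiv), THF, 0 °C to rt; pH 7 buffer work-up
Reagents that add atoms: none
Why: Fluoride cleaves the two aryl silyl ethers and the tertiary Et3Si ether, and the liberated C3 alkoxide displaces the adjacent primary tosylate (intramolecular Williamson reaction, 3-exo-tet) to close the epoxide; O7 is the nucleophile and C6 is not stereogenic, so C3 keeps its configuration.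

## Compound list

1 | isovanillin (3-hydroxy-4-methoxybenzaldehyde) | COc1ccc(C=O)cc1O | starting material
2 | 3-(tert-butyldimethylsilyloxy)-4-methoxybenzaldehyde | COc1ccc(C=O)cc1O[Si](C)(C)C(C)(C)C | intermediate
3 | allenylboronic acid pinacol ester | C=C=CB1OC(C)(C)C(C)(C)O1 | starting material
4 | pinacol borate ester of 5 | C#CC[C@H](OB1OC(C)(C)C(C)(C)O1)c1ccc(OC)c(O[Si](C)(C)C(C)(C)C)c1 | intermediate
5 | (1S)-1-[3-(tert-butyldimethylsilyloxy)-4-methoxyphenyl]but-3-yn-1-ol | C#CC[C@H](O)c1ccc(OC)c(O[Si](C)(C)C(C)(C)C)c1 | intermediate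
6 | (5S)-5-[3-(tert-butyldimethylsilyloxy)-4-methoxyphenyl]oxolan-3-one | O=C1CO[C@H](c2ccc(OC)c(O[Si](C)(C)C(C)(C)C)c2)C1 | intermediate
7 | lithium (5S)-5-aryl-2,5-dihydrofuran-3-olate (C3=C4 enolate of 6) | [Li]OC1=C[C@@H](c2ccc(OC)c(O[Si](C)(C)C(C)(C)C)c2)OC1 | intermediate
8 | triethyl{[(5S)-5-[3-(tert-butyldimethylsilyloxy)-4-methoxyphenyl]-2,5-dihydrofuran-3-yl]oxy}silane | CC[Si](CC)(CC)OC1=C[C@@H](c2ccc(OC)c(O[Si](C)(C)C(C)(C)C)c2)OC1 | intermediate
9 | homovanillic acid | COc1cc(CC(O)=O)ccc1O | starting material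
10 | tert-butyldimethylsilyl 2-[4-(tert-butyldimethylsilyloxy)-3-methoxyphenyl]acetate | COc1cc(CC(=O)O[Si](C)(C)C(C)(C)C)ccc1O[Si](C)(C)C(C)(C)C | intermediate
11 | 2-[4-(tert-butyldimethylsilyloxy)-3-methoxyphenyl]acetic acid | COc1cc(CC(O)=O)ccc1O[Si](C)(C)C(C)(C)C | intermediate
12 | 2-[4-(tert-butyldimethylsilyloxy)-3-methoxyphenyl]acetyl chloride | COc1cc(CC(Cl)=O)ccc1O[Si](C)(C)C(C)(C)C | intermediate
13 | [4-(tert-butyldimethylsilyloxy)-3-methoxyphenyl]ketene | COc1cc(C=C=O)ccc1O[Si](C)(C)C(C)(C)C | intermediate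
14 | (1S,4S,5R,7S)-4-[3-(tert-butyldimethylsilyloxy)-4-methoxyphenyl]-7-[4-(tert-butyldimethylsilyloxy)-3-methoxyphenyl]-1-(triethylsilyloxy)-3-oxabicyclo[3.2.0]heptan-6-one (cis-fused; ring B endo, ring A exo) | O=C1[C@@H](c3ccc(O[Si](C)(C)C(C)(C)C)c(OC)c3)[C@@]2(O[Si](CC)(CC)CC)CO[C@H](c3ccc(OC)c(O[Si](C)(C)C(C)(C)C)c3)[C@@H]12 | intermediate
15 | (2S,3R,4R)-2-[4-(tert-butyldimethylsilyloxy)-3-methoxyphenyl]-4-[3-(tert-butyldimethylsilyloxy)-4-methoxybenzyl]-3-(hydroxymethyl)-3-(triethylsilyloxy)cyclobutan-1-one | O=C1[C@@H](c2ccc(O[Si](C)(C)C(C)(C)C)c(OC)c2)[C@@](O[Si](CC)(CC)CC)(CO)[C@H]1Cc1ccc(OC)c(O[Si](C)(C)C(C)(C)C)c1 | intermediate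
16 | primary tosylate of 15 | O=C1[C@@H](c2ccc(O[Si](C)(C)C(C)(C)C)c(OC)c2)[C@@](O[Si](CC)(CC)CC)(COS(=O)(=O)c2ccc(C)cc2)[C@H]1Cc1ccc(OC)c(O[Si](C)(C)C(C)(C)C)c1 | intermediate
17 | [(2S,3S,4R)-2-[4-(tert-butyldimethylsilyloxy)-3-methoxyphenyl]-4-[3-(tert-butyldimethylsilyloxy)-4-methoxybenzyl]-5-oxo-3-(triethylsilyloxy)oxolan-3-yl]methyl 4-methylbenzenesulfonate | O=C1O[C@@H](c2ccc(O[Si](C)(C)C(C)(C)C)c(OC)c2)[C@@](O[Si](CC)(CC)CC)(COS(=O)(=O)c2ccc(C)cc2)[C@H]1Cc1ccc(OC)c(O[Si](C)(C)C(C)(C)C)c1 | intermediate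
18 | lactol of 17 (5-hydroxy, C5 epimers) | OC1O[C@@H](c2ccc(O[Si](C)(C)C(C)(C)C)c(OC)c2)[C@@](O[Si](CC)(CC)CC)(COS(=O)(=O)c2ccc(C)cc2)[C@H]1Cc1ccc(OC)c(O[Si](C)(C)C(C)(C)C)c1 | intermediate
19 | [(2S,3S,4S)-2-[4-(tert-butyldimethylsilyloxy)-3-methoxyphenyl]-4-[3-(tert-butyldimethylsilyloxy)-4-methoxybenzyl]-3-(triethylsilyloxy)oxolan-3-yl]methyl 4-methylbenzenesulfonate | C1O[C@@H](c2ccc(O[Si](C)(C)C(C)(C)C)c(OC)c2)[C@@](O[Si](CC)(CC)CC)(COS(=O)(=O)c2ccc(C)cc2)[C@H]1Cc1ccc(OC)c(O[Si](C)(C)C(C)(C)C)c1 | intermediate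
20 | [(2S,3S,4S)-3-hydroxy-4-(3-hydroxy-4-methoxybenzyl)-2-(4-hydroxy-3-methoxyphenyl)oxolan-3-yl]methyl 4-methylbenzenesulfonate | C1O[C@@H](c2ccc(O)c(OC)c2)[C@@](O)(COS(=O)(=O)c2ccc(C)cc2)[C@H]1Cc1ccc(OC)c(O)c1 | intermediate
21 | (3S,4S,7S)-7-(3-hydroxy-4-methoxybenzyl)-4-(4-hydroxy-3-methoxyphenyl)-1,5-dioxaspiro[2.4]heptane (CNP0184956.1) | COc1ccc(C[C@H]2CO[C@@H](c3ccc(O)c(OC)c3)[C@@]23CO3)cc1O | target

## Step count and risks

Total steps: 13. Longest linear sequence: 11 (steps 1–4, then 7–13).

Steps most likely to fail: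

1. Step 7 (key cycloaddition). The trisubstituted silyl enol ether is only a moderate ketenophile, so ketene dimerisation may outrun the cycloaddition; a zwitterionic pathway may end in silyl transfer and C-acylation instead of ring closure; and the amine may epimerise C2 of the product or eliminate silanolate from it. Fallback: generate the same ketene without base and at low stationary concentration by a Wolff rearrangement. This sets out from enol ether 8 and comes back at 14. Commercial acetovanillone would be silylated (TBSCl, imidazole) to 1-[4-(tert-butyldimethylsilyloxy)-3-methoxyphenyl]ethanone F1. LiN(SiMe3)2 and CF3CO2CH2CF3 at −78 °C give the trifluoroacetylated diketone F2, which is not isolated, and MsN3/Et3N converts it by detrifluoroacetylative diazo transfer into 2-diazo-1-[4-(tert-butyldimethylsilyloxy)-3-methoxyphenyl]ethanone F3. Irradiation of F3 (Pyrex-filtered Hg lamp, PhMe, rt) in the presence of 8 should give ketene 13 by aryl migration and then 14 by the same [2+2] step.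

2. Step 12 (lactol to oxolane). BF3 may ionise the benzylic C2–O1 bond of the electron-rich 2-aryl oxolane, which would epimerise C2 or lead to reductive ring opening, and it may strip the tertiary Et3Si ether. Fallback: replace the cationic deoxygenation by a radical one. This sets out from lactol 18 and comes back at 19. Treatment of 18 with 1,1'-thiocarbonyldiimidazole and cat. DMAP in CH2Cl2 should give the O-lactol imidazole-1-carbothioate F4. Barton–McCombie reduction (Bu3SnH, AIBN, PhMe, 80 °C) then cleaves the anomeric C5–O bond through the α-oxy radical and gives 19 without any Lewis acid.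

3. Step 3 (gold-catalysed oxidative cyclisation). The electron-rich benzylic carbinol may ionise at the Lewis-acidic gold centre, the gold carbene may be captured by the arene instead of the hydroxyl, or a second N-oxide may over-oxidise the carbene. Fallback: build the oxolanone without a carbene. This sets out from alcohol 5 and comes back at 6. Cycloisomerisation of 5 with Et3N·Mo(CO)5 (from Mo(CO)6, Et3N, hν, Et2O) through the molybdenum vinylidene should give (2S)-2-aryl-2,3-dihydrofuran F5. Hydroboration with 9-BBN places boron β to oxygen (alkylborane F6, not isolated), and NaBO3·4H2O oxidation gives (5S)-5-aryl-oxolan-3-ol F7 as a mixture at C3. Dess–Martin oxidation of F7 then gives 6.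

## Further compounds

F1 | step 7 | 1-[4-(tert-butyldimethylsilyloxy)-3-methoxyphenyl]ethanone | CC(=O)c1ccc(O[Si](C)(C)C(C)(C)C)c(OC)c1
F2 | step 7 | 1-[4-(tert-butyldimethylsilyloxy)-3-methoxyphenyl]-4,4,4-trifluorobutane-1,3-dione | O=C(CC(=O)C(F)(F)F)c1ccc(O[Si](C)(C)C(C)(C)C)c(OC)c1
F3 | step 7 | 2-diazo-1-[4-(tert-butyldimethylsilyloxy)-3-methoxyphenyl]ethanone | [N-]=[N+]=CC(=O)c1ccc(O[Si](C)(C)C(C)(C)C)c(OC)c1
F4 | step 12 | O-lactol imidazole-1-carbothioate of 18 | S=C(OC1O[C@@H](c2ccc(O[Si](C)(C)C(C)(C)C)c(OC)c2)[C@@](O[Si](CC)(CC)CC)(COS(=O)(=O)c2ccc(C)cc2)[C@H]1Cc1ccc(OC)c(O[Si](C)(C)C(C)(C)C)c1)n1ccnc1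
F5 | step 3 | (2S)-2-[3-(tert-butyldimethylsilyloxy)-4-methoxyphenyl]-2,3-dihydrofuran | C1=CO[C@H](c2ccc(OC)c(O[Si](C)(C)C(C)(C)C)c2)C1
F6 | step 3 | 9-[(5S)-5-aryl-oxolan-3-yl]-9-borabicyclo[3.3.1]nonane | C1CC2CCCC(C1)B2C1CO[C@H](c2ccc(OC)c(O[Si](C)(C)C(C)(C)C)c2)C1
F7 | step 3 | (5S)-5-[3-(tert-butyldimethylsilyloxy)-4-methoxyphenyl]oxolan-3-ol | OC1CO[C@H](c2ccc(OC)c(O[Si](C)(C)C(C)(C)C)c2)C1
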